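**Retrosynthetic overview**
- The C9 angelate is installed last; the C7 epoxy-ester and the C9 carbinol come together from one Evans–Tishchenko reaction of a 7-hydroxy-9-ketone with the epoxy-aldehyde.
- The 7-hydroxy-9-ketone comes from a tricyclic bis-enone (longipina-2,7-diene-1,9-dione) by ligand-controlled β-borylation/oxidation.
- Key disconnection: the C10–C11 cyclobutane bond of the 1,9-diketone. Both carbons are α-carbons; they are joined from a cis-fused bicyclo[5.4.0] bis-enone by coupling one enolate with the other after its conversion in situ into an α-iodo ketone (enolonium equivalent).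
- The bicycle comes from ring-closing metathesis and allylic oxidation of a cis-1,2-disubstituted cyclohexene, whose C4–C10 bond is set by a Johnson–Claisen rearrangement.
- Ring order: cyclohexenone (organocatalytic Michael/aldol, sets C5, from which all other ring stereocentres are relayed), then the seven-membered ring, then the cyclobutane.

Assumption: 1, 3, 17 and 21 are purchased; C1–C11 are longipinane labels (C1 ketone, C2=C3, cyclobutane C4/C5/C10/C11, C6 CMe2, C7 and C9 oxygenated, C8 CH2); the epoxy-acyl group is taken exactly as in the SMILES, (2S,3R) with the two methyls cis.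

**Step 1**
Reactants: 1 methyl 3,3-dimethylpent-4-enoate
Product: 2 3,3-dimethylpent-4-enal
Conditions: DIBAL-H (1.05 equiv), CH2Cl2, −78 °C; MeOH, Rochelle salt
Reagents that add atoms: none
Why: Low-temperature DIBAL half-reduction stops at the aluminium hemiacetal, which releases the aldehyde only on work-up (ester-to-aldehyde reduction); no stereocentre.

**Step 2**
Reactants: 2 3,3-dimethylpent-4-enal; 3 pent-1-en-3-one
Product: 5 (4R)-2-methyl-4-(2-methylbut-3-en-2-yl)cyclohex-2-en-1-one, via keto-aldehyde 4 (not isolated)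
Conditions: (S)-α,α-diphenylprolinol methyl ether (5 mol%), ethyl 3,4-dihydroxybenzoate (20 mol%), neat, 4 °C; then LiOH, i-PrOH, rt
Reagents that add atoms: none
Why: Enamine-catalysed asymmetric Michael addition (the diarylprolinol ether shields one enamine face and sets the future C5) followed by intramolecular aldol condensation, which can only close the six-membered 2-methyl-enone (Robinson-type annulation).

**Step 3**
Reactants: 5 (4R)-2-methyl-4-(2-methylbut-3-en-2-yl)cyclohex-2-en-1-one
Product: 6 (1S,4R)-2-methyl-4-(2-methylbut-3-en-2-yl)cyclohex-2-en-1-ol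
Conditions: (R)-Me-CBS (15 mol%), BH3·SMe2, THF, −30 °C
Reagents that add atoms: none
Why: Corey–Bakshi–Shibata reduction gives reagent-controlled 1,2-hydride delivery (α-substituted alkenyl arm as the large group), producing the 1S carbinol with OH cis to the C4 side chain and pseudo-axial.

**Step 4**
Reactants: 6 (1S,4R)-2-methyl-4-(2-methylbut-3-en-2-yl)cyclohex-2-en-1-ol
Product: 7 ethyl 2-[(1S,6R)-2-methyl-6-(2-methylbut-3-en-2-yl)cyclohex-2-en-1-yl]propanoate
Conditions: EtC(OEt)3 (6 equiv), EtCO2H (cat.), xylene, 140 °C (−EtOH)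
Reagents that add atoms: triethyl orthopropionate CCC(OCC)(OCC)OCC
Why: Johnson orthoester Claisen rearrangement transfers the ketene acetal suprafacially from the pseudo-axial C–O bond, so the new C4–C10 bond forms cis to the C5 side chain and the alkene moves to C2=C3; the propanoate α-centre is a mixture and is erased later.

**Step 5**
Reactants: 7 ethyl 2-[(1S,6R)-2-methyl-6-(2-methylbut-3-en-2-yl)cyclohex-2-en-1-yl]propanoate
Product: 9 4-[(1S,6R)-2-methyl-6-(2-methylbut-3-en-2-yl)cyclohex-2-en-1-yl]pent-1-en-3-one, via Weinreb amide 8 (not isolated)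
Conditions: MeNH(OMe)·HCl, i-PrMgCl, THF, −20 → 0 °C; then CH2=CHMgBr, 0 °C; inverse quench into cold 1 M HCl
Reagents that add atoms: N,O-dimethylhydroxylamine hydrochloride CNOC.Cl (N(OMe)Me of 8); vinylmagnesium bromide C=C[Mg]Br (vinyl of 9)
Why: Aminolysis by the chloromagnesium amide gives the Weinreb amide, whose stable magnesium chelate accepts one vinyl Grignard and collapses to the enone only on acidic quench (Weinreb ketone synthesis); ring stereocentres are untouched.

**Step 6**
Reactants: 9 4-[(1S,6R)-2-methyl-6-(2-methylbut-3-en-2-yl)cyclohex-2-en-1-yl]pent-1-en-3-one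
Product: 10 (4aS,9aR)-4,5,9,9-tetramethyl-1,2,4a,5,9,9a-hexahydro-6H-benzo[7]annulen-6-one
Conditions: Hoveyda–Grubbs II (5 mol%), toluene (2 mM), 80 °C
Reagents that add atoms: none
Why: Ring-closing metathesis of the vinyl ketone with the 1,1-dimethylallyl group is helped by the cis-1,2 arrangement and the gem-dimethyl effect and gives the cis-fused cyclohept-2-enone; the trisubstituted ring alkene is inert.

**Step 7**
Reactants: 10 (4aS,9aR)-4,5,9,9-tetramethyl-1,2,4a,5,9,9a-hexahydro-6H-benzo[7]annulen-6-one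
Product: 11 (4aS,9aR)-4,5,9,9-tetramethyl-4a,5,9,9a-tetrahydro-1H-benzo[7]annulene-2,6-dione
Conditions: Rh2(cap)4 (1 mol%), t-BuOOH (70% aq., 5 equiv), K2CO3, CH2Cl2, rt
Reagents that add atoms: tert-butyl hydroperoxide CC(C)(C)OO
Why: Radical allylic C–H oxidation attacks the only allylic methylene (C1) and turns the trisubstituted alkene into the 3-methyl-enone (valencene-to-nootkatone-type oxidation); the cycloheptenone has no γ-hydrogen.

**Step 8**
Reactants: 11 (4aS,9aR)-4,5,9,9-tetramethyl-4a,5,9,9a-tetrahydro-1H-benzo[7]annulene-2,6-dione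
Product: 14 longipina-2,7-diene-1,9-dione, via dilithium bis-dienolate 12 (not isolated), via C11-iodo lithium enolate 13 (not isolated)
Conditions: LDA (2.2 equiv), THF, −78 °C; then I2 (1.05 equiv), −78 → −20 °C, 5 mM
Reagents that add atoms: lithium diisopropylamide [Li]N(C(C)C)C(C)C (Li of 12 and 13); iodine II (I of 13)
Why: Proposed new method: double α′-deprotonation gives two cross-conjugated lithium dienolates whose only nucleophilic carbons are C10 and C11, held close by the cis ring fusion; iodine converts the less hindered C11 terminus into an α-iodo ketone (enolonium equivalent), which the neighbouring tetrasubstituted enolate carbon C10 displaces 4-exo-tet (or, after halogen exchange/electron transfer, the same bond forms by radical–enolate combination), giving the 1,4-diketone with quaternary C10 and C11 fixed by the ring fusion; the closest known reaction types are the I2- or Cu(II)-mediated intramolecular oxidative coupling of 1,6-dicarbonyl dianions to trans-1,2-diacylcyclobutanes and the intramolecular ketone-enolate alkylations that close the cyclobutane in copaene-type tricycles.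

**Step 9**
Reactants: 14 longipina-2,7-diene-1,9-dione
Product: 16 7-hydroxylongipin-2-ene-1,9-dione, via C7 pinacol boronate 15 (not isolated)
Conditions: CuCl (5 mol%), (R,S)-Josiphos (6 mol%), NaOt-Bu (10 mol%), B2pin2, MeOH, THF, rt; then NaBO3·4H2O, THF–H2O
Reagents that add atoms: bis(pinacolato)diboron CC1(C)OB(OC1(C)C)B1OC(C)(C)C(C)(C)O1 (Bpin of 15); sodium perborate [Na+].[Na+].O[B-]1(O)OO[B-](O)(O)OO1 (O of 16)
Why: Copper(I)-catalysed conjugate borylation takes place only at the β-monosubstituted cycloheptenone (the β,β-disubstituted verbenone-type enone is inert to phosphine–Cu–Bpin), the chiral ligand selecting between the two nearly equivalent enone faces to put boron on the C4-side face of C7, and perborate oxidation proceeds with retention.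

**Step 10**
Reactants: 17 (E)-2-methylbut-2-en-1-ol
Product: 18 [(2R,3R)-2,3-dimethyloxiran-2-yl]methanol
Conditions: Ti(Oi-Pr)4 (10 mol%), D-(−)-DIPT (12 mol%), t-BuOOH, 4 Å MS, CH2Cl2, −20 °C
Reagents that add atoms: tert-butyl hydroperoxide CC(C)(C)OO
Why: Sharpless asymmetric epoxidation of the E-trisubstituted allylic alcohol; the D-(−)-tartrate catalyst delivers oxygen to the face that gives the (2R,3R)-epoxy alcohol.

**Step 11**
Reactants: 18 [(2R,3R)-2,3-dimethyloxiran-2-yl]methanol
Product: 19 (2S,3R)-2,3-dimethyloxirane-2-carbaldehyde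
Conditions: TEMPO (10 mol%), PhI(OAc)2, CH2Cl2, rt; used as a solution
Reagents that add atoms: none
Why: TEMPO/oxoammonium oxidation converts the primary alcohol into the non-enolisable aldehyde without touching the epoxide; the C2 descriptor changes only through CIP priorities.

**Step 12**
Reactants: 16 7-hydroxylongipin-2-ene-1,9-dione; 19 (2S,3R)-2,3-dimethyloxirane-2-carbaldehyde
Product: 20 9-hydroxy-1-oxolongipin-2-en-7-yl (2S,3R)-2,3-dimethyloxirane-2-carboxylate
Conditions: 19 (4 equiv), SmI2 (30 mol%), THF, −10 °C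
Reagents that add atoms: none
Why: Evans–Tishchenko reduction: the samarium-bound hemiacetal formed from the C7 hydroxyl and 19 transfers hydride intramolecularly to the C9 ketone from the O7 face, giving the 1,3-anti (trans) C9 alcohol while the aldehyde carbon becomes the C7 ester carbonyl.

**Step 13**
Reactants: 20 9-hydroxy-1-oxolongipin-2-en-7-yl (2S,3R)-2,3-dimethyloxirane-2-carboxylate; 21 angelic acid
Product: 23 target CNP0149458.1, via angelic 2,4,6-trichlorobenzoic anhydride 22 (not isolated)
Conditions: 21, 2,4,6-Cl3C6H2COCl, Et3N, toluene, rt; then 20, 75 °C (no DMAP)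
Reagents that add atoms: 2,4,6-trichlorobenzoyl chloride O=C(Cl)c1c(Cl)cc(Cl)cc1Cl (aroyl of 22)
Why: Yamaguchi mixed-anhydride esterification without DMAP acylates the hindered C9 alcohol at the less hindered angeloyl carbonyl and preserves the Z geometry of the angelate.

**Compound list**
1 | methyl 3,3-dimethylpent-4-enoate | COC(=O)CC(C)(C)C=C | starting material
2 | 3,3-dimethylpent-4-enal | O=CCC(C)(C)C=C | intermediate
3 | pent-1-en-3-one (ethyl vinyl ketone) | C=CC(=O)CC | starting material
4 | (2S)-2-(2-methylbut-3-en-2-yl)-5-oxoheptanal | C=CC(C)(C)[C@@H](C=O)CCC(=O)CC | intermediate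
5 | (4R)-2-methyl-4-(2-methylbut-3-en-2-yl)cyclohex-2-en-1-one | C=CC(C)(C)[C@H]1C=C(C)C(=O)CC1 | intermediate
6 | (1S,4R)-2-methyl-4-(2-methylbut-3-en-2-yl)cyclohex-2-en-1-ol (1,4-cis) | C=CC(C)(C)[C@@H]1CC[C@H](O)C(C)=C1 | intermediate
7 | ethyl 2-[(1S,6R)-2-methyl-6-(2-methylbut-3-en-2-yl)cyclohex-2-en-1-yl]propanoate (1,6-cis; epimers at the propanoate α-carbon) | C=CC(C)(C)[C@@H]1CCC=C(C)[C@@H]1C(C)C(=O)OCC | intermediate
8 | N-methoxy-N-methyl-2-[(1S,6R)-2-methyl-6-(2-methylbut-3-en-2-yl)cyclohex-2-en-1-yl]propanamide | C=CC(C)(C)[C@@H]1CCC=C(C)[C@@H]1C(C)C(=O)N(C)OC | intermediate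
9 | 4-[(1S,6R)-2-methyl-6-(2-methylbut-3-en-2-yl)cyclohex-2-en-1-yl]pent-1-en-3-one | C=CC(C)(C)[C@@H]1CCC=C(C)[C@@H]1C(C)C(=O)C=C | intermediate
10 | (4aS,9aR)-4,5,9,9-tetramethyl-1,2,4a,5,9,9a-hexahydro-6H-benzo[7]annulen-6-one (cis-fused; C5 epimers) | O=C1C=CC(C)(C)[C@@H]2CCC=C(C)[C@@H]2C1C | intermediate
11 | (4aS,9aR)-4,5,9,9-tetramethyl-4a,5,9,9a-tetrahydro-1H-benzo[7]annulene-2,6-dione (cis-fused; C5 epimers) | O=C1C=CC(C)(C)[C@@H]2CC(=O)C=C(C)[C@@H]2C1C | intermediate
12 | dilithium 2,6-bis(dienolate) of 11 (enolate carbons = longipinane C10 and C11) | [Li]OC1C=CC(C)(C)[C@@H]2C=C(O[Li])C=C(C)[C@@H]2C=1C | intermediate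
13 | C11-iodo ketone of 11 as its C9 lithium dienolate | [Li]OC1C=CC(C)(C)[C@@H]2C(I)C(=O)C=C(C)[C@@H]2C=1C | intermediate
14 | longipina-2,7-diene-1,9-dione (2,6,6,9-tetramethyltricyclo[5.4.0.0^2,8]undeca-4,9-diene-3,11-dione; C4, C5, C10, C11 as in the target) | O=C1C=CC(C)(C)[C@@H]2[C@H]3C(=O)C=C(C)[C@@H]2[C@]31C | intermediate
15 | 7-(4,4,5,5-tetramethyl-1,3,2-dioxaborolan-2-yl)longipin-2-ene-1,9-dione (C7 as in the target) | O=C1C[C@@H](B2OC(C)(C)C(C)(C)O2)C(C)(C)[C@@H]2[C@H]3C(=O)C=C(C)[C@@H]2[C@]31C | intermediate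
16 | 7-hydroxylongipin-2-ene-1,9-dione (C7–OH on the C4-side face) | O=C1C[C@@H](O)C(C)(C)[C@@H]2[C@H]3C(=O)C=C(C)[C@@H]2[C@]31C | intermediate
17 | (E)-2-methylbut-2-en-1-ol (tiglyl alcohol) | C/C=C(\C)CO | starting material
18 | [(2R,3R)-2,3-dimethyloxiran-2-yl]methanol | OC[C@@]1(C)O[C@@H]1C | intermediate
19 | (2S,3R)-2,3-dimethyloxirane-2-carbaldehyde | O=C[C@@]1(C)O[C@@H]1C | intermediate
20 | 9-hydroxy-1-oxolongipin-2-en-7-yl (2S,3R)-2,3-dimethyloxirane-2-carboxylate (7,9-trans) | O[C@@H]1C[C@@H](OC(=O)[C@@]2(C)O[C@@H]2C)C(C)(C)[C@@H]2[C@H]3C(=O)C=C(C)[C@@H]2[C@]31C | intermediate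
21 | angelic acid, (Z)-2-methylbut-2-enoic acid | C/C=C(/C)C(=O)O | starting material
22 | angelic 2,4,6-trichlorobenzoic anhydride | C/C=C(/C)C(=O)OC(=O)c1c(Cl)cc(Cl)cc1Cl | intermediate
23 | CNP0149458.1: 9-[(Z)-2-methylbut-2-enoyloxy]-1-oxolongipin-2-en-7-yl (2S,3R)-2,3-dimethyloxirane-2-carboxylate | C/C=C(/C)C(=O)O[C@@H]1C[C@@H](OC(=O)[C@@]2(C)O[C@@H]2C)C(C)(C)[C@@H]2[C@H]3C(=O)C=C(C)[C@@H]2[C@]31C | target

**Step count**
Total: 13 steps. Longest linear sequence: 11 steps (1–9, 12, 13); the side branch (steps 10–11) joins at step 12.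

**Three steps most likely to fail**

Step 8 (cyclobutane-forming enolate/α-iodo-ketone coupling). The strained four-membered ring may lose out to O-alkylation (six-membered enol ether), intermolecular coupling or simple α-iodination. The fallback sets out from 11 and comes back at 14. Compound 11 is silylated (LDA, TMSCl, −78 °C) to the isolable bis(trimethylsilyl) dienol ether F1. Treatment with iodosylbenzene/BF3·OEt2 (CH2Cl2, −78 → −40 °C) turns the less hindered C11 silyl enol ether into an α-(phenyl-λ3-iodanyl) ketone, a discrete enolonium species, which is captured intramolecularly by the neutral C10 silyl enol ether. This avoids the dianion and molecular iodine altogether and gives 14.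

Step 9 (C7 oxygenation). The two faces of the cycloheptenone are almost equivalent, so the sense and level of ligand control cannot be predicted; the antipodal ligand is the first thing to try, and the neopentyl β-carbon may react slowly. The fallback sets out from 14 and comes back at 16. Amine-salt-catalysed asymmetric nucleophilic epoxidation (9-amino-9-deoxy-epi-cinchona alkaloid·TFA, aqueous H2O2) gives the 7,8-epoxy-1,9-dione F2. Regioselective reductive cleavage of the Cα–O bond (sodium phenylseleno(triethoxy)borate, EtOH/AcOH, or SmI2 at −90 °C) keeps the C7–O bond and delivers 16.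

Step 12 (Evans–Tishchenko with an α,β-epoxy aldehyde). Sm(II)/Sm(III) may open the epoxide, and the hindered C9 ketone may transfer hydride slowly. The fallback sets out from 16 and comes back at 23. Evans–Tishchenko reduction with acetaldehyde gives the 7-acetate 9-alcohol F3, and Yamaguchi angeloylation as in step 13 gives the 7-acetate 9-angelate F4. Selective acetate methanolysis (K2CO3, MeOH, 0 °C; the hindered conjugated angelate survives) gives the 7-alcohol 9-angelate F5. Yamaguchi esterification with (2S,3R)-2,3-dimethyloxirane-2-carboxylic acid F6 (from 19 by Pinnick oxidation) then gives 23.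

**Further compounds**
F1 | step 8 | 2,6-bis(trimethylsilyl) bis-dienol ether of 11 | C[Si](C)(C)OC1C=CC(C)(C)[C@@H]2C=C(O[Si](C)(C)C)C=C(C)[C@@H]2C=1C
F2 | step 9 | 7,8-epoxylongipin-2-ene-1,9-dione (epoxide oxygen on the C4-side face) | O=C1[C@H]2O[C@H]2C(C)(C)[C@@H]3[C@H]4C(=O)C=C(C)[C@@H]3[C@]41C
F3 | step 12 | 9-hydroxy-1-oxolongipin-2-en-7-yl acetate | O[C@@H]1C[C@@H](OC(C)=O)C(C)(C)[C@@H]2[C@H]3C(=O)C=C(C)[C@@H]2[C@]31C
F4 | step 12 | 7-acetoxy-1-oxolongipin-2-en-9-yl (Z)-2-methylbut-2-enoate | C/C=C(/C)C(=O)O[C@@H]1C[C@@H](OC(C)=O)C(C)(C)[C@@H]2[C@H]3C(=O)C=C(C)[C@@H]2[C@]31C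
F5 | step 12 | 7-hydroxy-1-oxolongipin-2-en-9-yl (Z)-2-methylbut-2-enoate | C/C=C(/C)C(=O)O[C@@H]1C[C@@H](O)C(C)(C)[C@@H]2[C@H]3C(=O)C=C(C)[C@@H]2[C@]31C
F6 | step 12 | (2S,3R)-2,3-dimethyloxirane-2-carboxylic acid | OC(=O)[C@@]1(C)O[C@@H]1C
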